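The pyranone ring (ring C) is closed last between C3 and C2. C2 is a benzylic methine bonded to O1 and to the electron-rich 2,4-dioxygenated ring B, so in an open precursor its methylene C–H bonds are hydridic, and C3 lies alpha to the C4 ketone and can be made a carbenoid. The precursor is therefore a ring A aryl diazomethyl ketone whose ortho oxygen carries a 2,4-bis(silyloxy)benzyl group: a chiral dirhodium carboxylate inserts the carbenoid into one diastereotopic benzylic C–H bond and gives the flavanone with C2 set. The (R)-side chain comes from an Evans dienolate alkylation and is joined to ring A by Negishi coupling.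

Key step: step 14

Assumption: the sense of induction in step 14 cannot be predicted with confidence; the enantiomer of Rh2(PTTL)4 that leads to 2S is used, and a model substrate would show which one this is.

Abbreviations: TBS = tert-butyldimethylsilyl, TES = triethylsilyl, Rh2(PTTL)4 = dirhodium tetrakis(N-phthaloyl-tert-leucinate), SPhos = 2-dicyclohexylphosphino-2',6'-dimethoxybiphenyl, DIAD = diisopropyl azodicarboxylate.

**Side chain (steps 1–6)**

Step 1
Reactants: 1 (S)-4-benzyl-1,3-oxazolidin-2-one; 2 3-methylbut-2-enoyl chloride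
Product: 4 (S)-4-benzyl-3-(3-methylbut-2-enoyl)-1,3-oxazolidin-2-one, via lithium oxazolidinide 3 (not isolated)
Conditions: n-BuLi, THF, −78 °C; then 2, −78 → 0 °C
Reagents that add atoms: none
Why: N-acylation of the lithiated Evans auxiliary by the acid chloride should give the imide without touching the auxiliary stereocentre.

Step 2
Reactants: 4 (S)-4-benzyl-3-(3-methylbut-2-enoyl)-1,3-oxazolidin-2-one; 5 1-bromo-3-methylbut-2-ene (prenyl bromide)
Product: 7 (4S)-4-benzyl-3-[(2S)-5-methyl-2-(prop-1-en-2-yl)hex-4-enoyl]-1,3-oxazolidin-2-one, via sodium dienolate 6 (not isolated)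
Conditions: NaHMDS, THF, −78 °C; then 5, −78 → −40 °C
Reagents that add atoms: none
Why: Deconjugative Evans alkylation: gamma-deprotonation gives the chelated (Z)-dienolate, which should be alkylated at the alpha carbon (SN2 on the allylic bromide) from the face opposite the benzyl group, setting the (2S) centre that becomes the (R) side-chain centre of the target.

Step 3
Reactants: 7 (4S)-4-benzyl-3-[(2S)-5-methyl-2-(prop-1-en-2-yl)hex-4-enoyl]-1,3-oxazolidin-2-one
Product: 8 (4S)-4-benzyl-3-[(2S)-3-(3,3-dimethyloxiran-2-yl)-2-(prop-1-en-2-yl)propanoyl]-1,3-oxazolidin-2-one (both oxirane epimers)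
Conditions: mCPBA (1.05 equiv), NaHCO3, CH2Cl2, −10 → 0 °C
Reagents that add atoms: mCPBA, O=C(OO)c1cccc(Cl)c1
Why: Prilezhaev epoxidation should select the more electron-rich trisubstituted alkene over the 1,1-disubstituted isopropenyl group; the oxirane CH centre is uncontrolled but is erased in step 4.

Step 4
Reactants: 8 (4S)-4-benzyl-3-[(2S)-3-(3,3-dimethyloxiran-2-yl)-2-(prop-1-en-2-yl)propanoyl]-1,3-oxazolidin-2-one
Product: 9 (2S)-5-methyl-2-(prop-1-en-2-yl)hexane-1,5-diol
Conditions: LiAlH4, THF, 0 °C → reflux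
Reagents that add atoms: none
Why: Hydride reduction should cleave the imide to the primary alcohol (auxiliary released) and open the trisubstituted oxirane by SN2 attack at its CH carbon to give the tertiary alcohol, leaving the allylic stereocentre untouched.

Step 5
Reactants: 9 (2S)-5-methyl-2-(prop-1-en-2-yl)hexane-1,5-diol
Product: 10 (5S)-6-iodo-2-methyl-5-(prop-1-en-2-yl)hexan-2-ol
Conditions: I2, PPh3, imidazole, CH2Cl2, 0 °C
Reagents that add atoms: iodine, II
Why: Appel-type iodination proceeds by SN2 displacement of the primary oxyphosphonium ion, and the tertiary alcohol should not react at 0 °C.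

Step 6
Reactants: 10 (5S)-6-iodo-2-methyl-5-(prop-1-en-2-yl)hexan-2-ol
Product: 11 triethyl{[(5S)-6-iodo-2-methyl-5-(prop-1-en-2-yl)hexan-2-yl]oxy}silane
Conditions: TESOTf, 2,6-lutidine, CH2Cl2, −78 → 0 °C
Reagents that add atoms: triethylsilyl trifluoromethanesulfonate, CC[Si](CC)(CC)OS(=O)(=O)C(F)(F)F
Why: Silylation with the silyl triflate should cap the hindered tertiary alcohol so that it survives the organozinc, enolate and carbenoid steps.

**Ring B benzyl alcohol (steps 7–8)**

Step 7
Reactants: 12 2,4-dihydroxybenzaldehyde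
Product: 13 2,4-bis(tert-butyldimethylsilyloxy)benzaldehyde
Conditions: TBSCl (2.4 equiv), imidazole, DMF, rt
Reagents that add atoms: tert-butyldimethylsilyl chloride, CC(C)(C)[Si](C)(C)Cl
Why: Imidazole-promoted silylation should protect both phenols, including the chelated ortho hydroxyl, in DMF.

Step 8
Reactants: 13 2,4-bis(tert-butyldimethylsilyloxy)benzaldehyde
Product: 14 [2,4-bis(tert-butyldimethylsilyloxy)phenyl]methanol
Conditions: NaBH4, THF/EtOH, −20 → 0 °C; aq NH4Cl
Reagents that add atoms: none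
Why: Borohydride reduction of the aldehyde at low temperature with a buffered quench should give the benzylic alcohol before aryl-to-alkyl silyl migration can occur.

**Ring A and assembly (steps 9–15)**

Step 9
Reactants: 15 1-(2,4-dihydroxy-6-methoxyphenyl)ethan-1-one
Product: 16 1-(2,4-dihydroxy-3-iodo-6-methoxyphenyl)ethan-1-one
Conditions: I2 (0.4 equiv), HIO3 (0.2 equiv), EtOH/H2O, 35 °C
Reagents that add atoms: iodine, II; iodic acid, O[I](=O)=O
Why: Electrophilic aromatic iodination should occur at C3, which is flanked by both free hydroxyls, ortho to the chelated 2-OH and para to the methoxy group, as with resacetophenone under these conditions; this carbon becomes C8.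

Step 10
Reactants: 16 1-(2,4-dihydroxy-3-iodo-6-methoxyphenyl)ethan-1-one
Product: 17 1-[4-(tert-butyldimethylsilyloxy)-2-hydroxy-3-iodo-6-methoxyphenyl]ethan-1-one
Conditions: TBSCl (1.05 equiv), imidazole, CH2Cl2, 0 °C
Reagents that add atoms: tert-butyldimethylsilyl chloride, CC(C)(C)[Si](C)(C)Cl
Why: Silylation should select the 4-OH because the 2-OH is tied up in a hydrogen bond to the acetyl carbonyl.

Step 11
Reactants: 17 1-[4-(tert-butyldimethylsilyloxy)-2-hydroxy-3-iodo-6-methoxyphenyl]ethan-1-one; 14 [2,4-bis(tert-butyldimethylsilyloxy)phenyl]methanol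
Product: 18 1-[2-{[2,4-bis(tert-butyldimethylsilyloxy)phenyl]methoxy}-4-(tert-butyldimethylsilyloxy)-3-iodo-6-methoxyphenyl]ethan-1-one
Conditions: PPh3, DIAD, THF, 0 °C → rt
Reagents that add atoms: none
Why: Mitsunobu etherification of the acidic ortho-acyl phenol with the primary benzylic alcohol should form the O1–CH2 bond under neutral conditions that spare the aryl silyl ethers.

Step 12
Reactants: 11 triethyl{[(5S)-6-iodo-2-methyl-5-(prop-1-en-2-yl)hexan-2-yl]oxy}silane; 18 1-[2-{[2,4-bis(tert-butyldimethylsilyloxy)phenyl]methoxy}-4-(tert-butyldimethylsilyloxy)-3-iodo-6-methoxyphenyl]ethan-1-one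
Product: 20 1-[2-{[2,4-bis(tert-butyldimethylsilyloxy)phenyl]methoxy}-4-(tert-butyldimethylsilyloxy)-6-methoxy-3-{(2R)-5-methyl-2-(prop-1-en-2-yl)-5-[(triethylsilyl)oxy]hexyl}phenyl]ethan-1-one, via alkylzinc iodide 19 (not isolated)
Conditions: Zn dust, LiCl, THF, 40 °C; then 18, Pd(OAc)2 (5 mol %), SPhos (10 mol %), THF, 50 °C
Reagents that add atoms: none
Why: Zinc insertion into the primary C–I bond and Negishi coupling with the aryl iodide should join chain and ring A, since the SPhos–palladium catalyst accepts di-ortho-substituted aryl iodides, the alkylzinc tolerates ketone and silyl ethers, and the stereocentre beta to zinc is not involved.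

Step 13
Reactants: 20 1-[2-{[2,4-bis(tert-butyldimethylsilyloxy)phenyl]methoxy}-4-(tert-butyldimethylsilyloxy)-6-methoxy-3-{(2R)-5-methyl-2-(prop-1-en-2-yl)-5-[(triethylsilyl)oxy]hexyl}phenyl]ethan-1-one
Product: 23 2-diazo-1-[2-{[2,4-bis(tert-butyldimethylsilyloxy)phenyl]methoxy}-4-(tert-butyldimethylsilyloxy)-6-methoxy-3-{(2R)-5-methyl-2-(prop-1-en-2-yl)-5-[(triethylsilyl)oxy]hexyl}phenyl]ethan-1-one, via lithium enolate 21 (not isolated), via trifluoroacetyl ketone 22 (not isolated)
Conditions: LiHMDS, THF, −78 °C; CF3CO2CH2CF3; then MsN3, Et3N, H2O (1 equiv), MeCN, rt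
Reagents that add atoms: methanesulfonyl azide, CS(=O)(=O)N=[N+]=[N-]
Why: Danheiser detrifluoroacetylative diazo transfer: the kinetic methyl ketone enolate is trifluoroacetylated and the activated 1,3-diketone should undergo Regitz diazo transfer with loss of the trifluoroacetyl group to give the terminal diazo ketone.

Step 14
Reactants: 23 2-diazo-1-[2-{[2,4-bis(tert-butyldimethylsilyloxy)phenyl]methoxy}-4-(tert-butyldimethylsilyloxy)-6-methoxy-3-{(2R)-5-methyl-2-(prop-1-en-2-yl)-5-[(triethylsilyl)oxy]hexyl}phenyl]ethan-1-one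
Product: 24 (2S)-2-[2,4-bis(tert-butyldimethylsilyloxy)phenyl]-7-(tert-butyldimethylsilyloxy)-5-methoxy-8-{(2R)-5-methyl-2-(prop-1-en-2-yl)-5-[(triethylsilyl)oxy]hexyl}-2,3-dihydro-4H-chromen-4-one
Conditions: Rh2(PTTL)4 (2 mol %) as the single enantiomer leading to 2S, CH2Cl2, 4 Å MS, −20 °C → rt, slow addition of 23
Reagents that add atoms: none
Why: The dirhodium tetracarboxylate (divalent rhodium) decomposes the diazo ketone with loss of N2 to an electrophilic rhodium carbenoid at C3, which inserts into a benzylic C–H bond of the OCH2Ar group through a concerted, hydride-transfer-like three-centre transition state, forming the C3–C2 bond and moving that hydrogen to C3. The closest known reaction type is the enantioselective dirhodium-carboxylate-catalysed intramolecular C–H insertion of 2-alkoxyaryl alpha-diazo ketones next to the ether oxygen, which gives chroman-4-ones. Ring C closes as a formal 1,6-insertion through a six-membered cyclic transition state, the only C–H insertion ring size open because the 1,5-position is O1 itself. The new stereocentre C2 is set under catalyst control: the chiral phthalimido-carboxylate ligands distinguish the two diastereotopic benzylic hydrogens, and the remote side-chain centre should have no influence. The step needs insertion to win over attack of O1 on the carbenoid (oxonium ylide, then [1,2]-benzyl shift) and over insertion into the C5 methoxy group; the benzylic C–H is doubly activated by O1 and the 2,4-bis(silyloxy)phenyl ring, O1 is crowded by its two ortho neighbours and deactivated by the ortho acyl group, and the OCH3 bonds are primary and unactivated.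

Step 15
Reactants: 24 (2S)-2-[2,4-bis(tert-butyldimethylsilyloxy)phenyl]-7-(tert-butyldimethylsilyloxy)-5-methoxy-8-{(2R)-5-methyl-2-(prop-1-en-2-yl)-5-[(triethylsilyl)oxy]hexyl}-2,3-dihydro-4H-chromen-4-one
Product: 25 (2S)-2-(2,4-dihydroxyphenyl)-7-hydroxy-8-[(2R)-5-hydroxy-5-methyl-2-(prop-1-en-2-yl)hexyl]-5-methoxy-2,3-dihydro-4H-chromen-4-one
Conditions: TBAF, AcOH (1:1), THF, 0 °C → rt
Reagents that add atoms: none
Why: Fluoride desilylation buffered with acetic acid should remove the three aryl TBS groups and the tertiary TES group without forming free phenoxides that could open ring C by retro-oxa-Michael reaction and scramble C2.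

**Compound list**

1 | (S)-4-benzyl-1,3-oxazolidin-2-one | O=C1N[C@@H](Cc2ccccc2)CO1 | starting material
2 | 3-methylbut-2-enoyl chloride | CC(C)=CC(=O)Cl | starting material
3 | lithium (S)-4-benzyl-2-oxo-1,3-oxazolidin-3-ide | [Li+].O=C1[N-][C@@H](Cc2ccccc2)CO1 | intermediate
4 | (S)-4-benzyl-3-(3-methylbut-2-enoyl)-1,3-oxazolidin-2-one | CC(C)=CC(=O)N1[C@@H](Cc2ccccc2)COC1=O | intermediate
5 | 1-bromo-3-methylbut-2-ene (prenyl bromide) | CC(C)=CCBr | starting material
6 | sodium (Z)-dienolate of 4 | [Na+].C=C(C)/C=C(\[O-])N1[C@@H](Cc2ccccc2)COC1=O | intermediate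
7 | (4S)-4-benzyl-3-[(2S)-5-methyl-2-(prop-1-en-2-yl)hex-4-enoyl]-1,3-oxazolidin-2-one | C=C(C)[C@H](CC=C(C)C)C(=O)N1[C@@H](Cc2ccccc2)COC1=O | intermediate
8 | (4S)-4-benzyl-3-[(2S)-3-(3,3-dimethyloxiran-2-yl)-2-(prop-1-en-2-yl)propanoyl]-1,3-oxazolidin-2-one (oxirane epimers) | C=C(C)[C@H](CC1OC1(C)C)C(=O)N1[C@@H](Cc2ccccc2)COC1=O | intermediate
9 | (2S)-5-methyl-2-(prop-1-en-2-yl)hexane-1,5-diol | C=C(C)[C@H](CCC(C)(C)O)CO | intermediate
10 | (5S)-6-iodo-2-methyl-5-(prop-1-en-2-yl)hexan-2-ol | C=C(C)[C@H](CCC(C)(C)O)CI | intermediate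
11 | triethyl{[(5S)-6-iodo-2-methyl-5-(prop-1-en-2-yl)hexan-2-yl]oxy}silane | C=C(C)[C@H](CCC(C)(C)O[Si](CC)(CC)CC)CI | intermediate
12 | 2,4-dihydroxybenzaldehyde | O=Cc1ccc(O)cc1O | starting material
13 | 2,4-bis(tert-butyldimethylsilyloxy)benzaldehyde | O=Cc1ccc(O[Si](C)(C)C(C)(C)C)cc1O[Si](C)(C)C(C)(C)C | intermediate
14 | [2,4-bis(tert-butyldimethylsilyloxy)phenyl]methanol | OCc1ccc(O[Si](C)(C)C(C)(C)C)cc1O[Si](C)(C)C(C)(C)C | intermediate
15 | 1-(2,4-dihydroxy-6-methoxyphenyl)ethan-1-one | CC(=O)c1c(O)cc(O)cc1OC | starting material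
16 | 1-(2,4-dihydroxy-3-iodo-6-methoxyphenyl)ethan-1-one | CC(=O)c1c(O)c(I)c(O)cc1OC | intermediate
17 | 1-[4-(tert-butyldimethylsilyloxy)-2-hydroxy-3-iodo-6-methoxyphenyl]ethan-1-one | CC(=O)c1c(O)c(I)c(O[Si](C)(C)C(C)(C)C)cc1OC | intermediate
18 | 1-[2-{[2,4-bis(TBS-oxy)phenyl]methoxy}-4-(TBS-oxy)-3-iodo-6-methoxyphenyl]ethan-1-one | CC(=O)c1c(OCc2ccc(O[Si](C)(C)C(C)(C)C)cc2O[Si](C)(C)C(C)(C)C)c(I)c(O[Si](C)(C)C(C)(C)C)cc1OC | intermediate
19 | iodo{(2S)-5-methyl-2-(prop-1-en-2-yl)-5-[(triethylsilyl)oxy]hexyl}zinc | C=C(C)[C@H](CCC(C)(C)O[Si](CC)(CC)CC)C[Zn]I | intermediate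
20 | 1-[2-{[2,4-bis(TBS-oxy)phenyl]methoxy}-4-(TBS-oxy)-6-methoxy-3-{(2R)-5-methyl-2-(prop-1-en-2-yl)-5-[(triethylsilyl)oxy]hexyl}phenyl]ethan-1-one | C=C(C)[C@H](CCC(C)(C)O[Si](CC)(CC)CC)Cc1c(O[Si](C)(C)C(C)(C)C)cc(OC)c(C(C)=O)c1OCc1ccc(O[Si](C)(C)C(C)(C)C)cc1O[Si](C)(C)C(C)(C)C | intermediate
21 | lithium enolate of 20 | [Li+].C=C(C)[C@H](CCC(C)(C)O[Si](CC)(CC)CC)Cc1c(O[Si](C)(C)C(C)(C)C)cc(OC)c(C(=C)[O-])c1OCc1ccc(O[Si](C)(C)C(C)(C)C)cc1O[Si](C)(C)C(C)(C)C | intermediate
22 | 4,4,4-trifluoro-1-aryl-butane-1,3-dione from 20 (aryl as in 20) | C=C(C)[C@H](CCC(C)(C)O[Si](CC)(CC)CC)Cc1c(O[Si](C)(C)C(C)(C)C)cc(OC)c(C(=O)CC(=O)C(F)(F)F)c1OCc1ccc(O[Si](C)(C)C(C)(C)C)cc1O[Si](C)(C)C(C)(C)C | intermediate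
23 | 2-diazo-1-aryl-ethan-1-one from 20 (aryl as in 20) | C=C(C)[C@H](CCC(C)(C)O[Si](CC)(CC)CC)Cc1c(O[Si](C)(C)C(C)(C)C)cc(OC)c(C(=O)C=[N+]=[N-])c1OCc1ccc(O[Si](C)(C)C(C)(C)C)cc1O[Si](C)(C)C(C)(C)C | intermediate
24 | (2S)-2-[2,4-bis(TBS-oxy)phenyl]-7-(TBS-oxy)-5-methoxy-8-{(2R)-5-methyl-2-(prop-1-en-2-yl)-5-[(triethylsilyl)oxy]hexyl}-2,3-dihydro-4H-chromen-4-one | C=C(C)[C@H](CCC(C)(C)O[Si](CC)(CC)CC)Cc1c(O[Si](C)(C)C(C)(C)C)cc(OC)c2c1O[C@H](c1ccc(O[Si](C)(C)C(C)(C)C)cc1O[Si](C)(C)C(C)(C)C)CC2=O | intermediate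
25 | (2S)-2-(2,4-dihydroxyphenyl)-7-hydroxy-8-[(2R)-5-hydroxy-5-methyl-2-(prop-1-en-2-yl)hexyl]-5-methoxy-2,3-dihydro-4H-chromen-4-one | C=C(C)[C@H](CCC(C)(C)O)Cc1c(O)cc(OC)c2c1O[C@H](c1ccc(O)cc1O)CC2=O | target

**Step count and risks**

Total step count: 15. Longest linear sequence: 10 steps (steps 1–6, then 12–15).

Step 14 is the most likely to fail. The carbenoid may be intercepted by O1 to give an oxonium ylide that undergoes [1,2]-shift of the electron-rich benzyl group, and the twisted 2,6-disubstituted aryl ketone may slow insertion and erode discrimination of the diastereotopic hydrogens. The fallback sets out from 20 and returns at 24. It closes the same ring at the oxocarbenium level: the lithium enolate 21 of ketone 20 is O-acetylated with Ac2O to the enol acetate F1. F1 is then treated with DDQ, 2,6-dichloropyridine and LiClO4 in 1,2-dichloroethane. Hydride abstraction from the benzylic ether methylene gives an aryl-stabilised oxocarbenium ion, which the enol acetate traps in a 6-endo closure of the C2–C3 bond, the acetyl group being lost on work-up. Without catalyst control this should give 24 together with its 2R epimer F2; the two are diastereomers and would be separated by preparative HPLC before 24 goes on to step 15.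

Step 12 is the second risk. Oxidative addition and transmetalation at the aryl iodide, which is flanked by a silyloxy and a benzyloxy group, may be slow, so that protodezincation and hydrodeiodination take over. The fallback sets out from 11 and 17 and returns at 20. It changes the order of bond formation: the alkylzinc iodide 19 is added slowly to the less hindered free iodophenol 17 under the same Pd(OAc)2/SPhos catalysis, where cross-coupling should outpace protonation of the organozinc, to give the phenol F3. F3 is then etherified with alcohol 14 under Mitsunobu conditions to give 20.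

Step 11 is the third risk. The chelated, doubly ortho-substituted phenol may react sluggishly, and the activated benzylic oxyphosphonium ion may ionise and alkylate the reduced azodicarboxylate instead. The fallback sets out from 14 and 17 and returns at 18. Alcohol 14 is converted with CBr4 and PPh3 (CH2Cl2, 0 °C) into 2,4-bis(tert-butyldimethylsilyloxy)benzyl bromide F4, which is used at once in a Williamson etherification of phenol 17 (K2CO3, acetone, rt).

Further compounds
F1 | step 14 | 1-aryl-ethenyl acetate, enol acetate of 20 (aryl as in 20) | C=C(C)[C@H](CCC(C)(C)O[Si](CC)(CC)CC)Cc1c(O[Si](C)(C)C(C)(C)C)cc(OC)c(C(=C)OC(C)=O)c1OCc1ccc(O[Si](C)(C)C(C)(C)C)cc1O[Si](C)(C)C(C)(C)C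
F2 | step 14 | (2R) epimer of 24 | C=C(C)[C@H](CCC(C)(C)O[Si](CC)(CC)CC)Cc1c(O[Si](C)(C)C(C)(C)C)cc(OC)c2c1O[C@@H](c1ccc(O[Si](C)(C)C(C)(C)C)cc1O[Si](C)(C)C(C)(C)C)CC2=O
F3 | step 12 | 1-[4-(TBS-oxy)-2-hydroxy-6-methoxy-3-{(2R)-5-methyl-2-(prop-1-en-2-yl)-5-[(triethylsilyl)oxy]hexyl}phenyl]ethan-1-one | C=C(C)[C@H](CCC(C)(C)O[Si](CC)(CC)CC)Cc1c(O[Si](C)(C)C(C)(C)C)cc(OC)c(C(C)=O)c1O
F4 | step 11 | 2,4-bis(tert-butyldimethylsilyloxy)benzyl bromide | BrCc1ccc(O[Si](C)(C)C(C)(C)C)cc1O[Si](C)(C)C(C)(C)C
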